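The charge is conserved: starting material, target, over-reacted product, over-reaction product and decomposition product always add up to the 10 mM charged. So I follow the pool of starting material plus target, which shrinks as target leaves through its two irreversible exits.

starting material 10 mM; gas phase 2.6 mM (held); time 10 s

    dissolved gas + target → over-reacted product (k1 = 102 L mol⁻¹ s⁻¹)
    starting material + dissolved gas ⇌ target (K2 = 260 L mol⁻¹, k2 = 286 L mol⁻¹ s⁻¹)
    gas phase ⇌ dissolved gas, rate k3*(csat - [dissolved gas]) (k3 = 1.23 s⁻¹, csat = 2.6 mM)
    starting material → decomposition product (k4 = 1.47 × 10⁻⁴ s⁻¹)
    target → over-reaction product (k5 = 0.457 s⁻¹)

- the target standing at 10 s, as a percentage of the starting material charged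
- the change that raises the amount of target at 10 s, in percent of the starting material charged most ("none" if none brings more than 2 percentage points) (dawn / autumn / none)
- amount of target at 10 s, in percent of the starting material charged, after dawn

- dawn: doubling the transfer coefficient of step 3, all else as stated
- autumn: doubling the saturation concentration of gas phase, all else as stated

- at the start none of the gas is dissolved
- run time (flask): 10 s

Let c be the dissolved gas, first held at 2.6 mM. With the reversible step by itself, target over starting material goes to 0.676. Target also falls back at 1.10 s⁻¹, and adding its loss to over-reaction product lowers the ratio to 0.478. Adding the reaction with dissolved gas gives the quantity I carry, the standing ratio r: the forward constant times c, divided by the sum of target's loss constants, 0.408 at saturation. This is a quasi-steady state, because target's lifetime of 0.549 s is shorter than the run. I drop decomposition, whose half-life of 79 min is far longer than the run.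

The pool decays at g, the two exits' constants times target's share, r over r plus one: 0.209 s⁻¹ at saturation. But the gas lags. At the start, transfer balances uptake by the full charge at c = 0.782 mM, where g is 0.0645 s⁻¹. Joining the ends by their mean, a rough step, leaves 25.4% of the pool, and the late share makes that 7.37% target. Dawn, the doubled transfer coefficient, lifts the early level to 1.20 mM and g there to 0.0985 s⁻¹, giving 6.22%. Autumn, the doubled saturation concentration, reckoned alike, gives 2.82%. Both are lower than 7.37%, so I choose none.

The forecast, a little apart from my numbers, says 7.3%, none, and 6% after dawn, holding that “More gas, whether through faster transfer or higher saturation, only speeds that drain”. The simulation gives 7.26%, none as the best change (dawn −1.7 percentage points, autumn −5.3 points), and 5.51% after dawn.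

In this flask, target's half-life by loss to over-reaction product, 1.5 s, is short against the run, and r at saturation times the 19.4% of starting material standing at 10.0 s, with dissolved gas at 2.11 mM, makes 7.91% of target, against 7.26% read. In the same flask read at 15 s, r at saturation times 6.96% of starting material makes 2.84%, and the reading is 2.97%.

(All constants are those of an exercise; no experiment stands behind them.)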